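I start from the easy step: the intermediate turns into target or into the isomer of the product and back, and neither exchange uses reagent.

    intermediate ⇌ target (K1 = 2.2, k1 = 0.0049 s⁻¹, Ea1 = 80.0 kJ mol⁻¹, ΔH1 = −40.0 kJ mol⁻¹)
    reagent + target → over-reaction product (k2 = 0.0040 M⁻¹ s⁻¹, Ea2 = 74.0 kJ mol⁻¹)
    intermediate ⇌ isomer of the product (K3 = 2.3, k3 = 0.0024 s⁻¹, Ea3 = 81.0 kJ mol⁻¹, ΔH3 = −29.0 kJ mol⁻¹)
    gas ⇌ reagent, rate k4*(csat - [reagent]) (k4 = 0.0049 s⁻¹, csat = 110 mM)
    2 reagent → self-condensation product (k5 = 0.018 M⁻¹ s⁻¹, Ea5 = 63.0 kJ mol⁻¹)
    substrate + reagent → intermediate + released group (k6 = 0.0016 M⁻¹ s⁻¹, Ea6 = 79.0 kJ mol⁻¹)
    (constants at 35 °C)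

| flask | substrate | gas | temperature | time |
|---|---|---|---|---|
| green | 2.0 M | 110 mM (held) | 60 °C | 2.5 h |
| teal | 2.0 M | 110 mM (held) | 85 °C | 2.5 h |
| blue | 2.0 M | 110 mM (held) | 35 °C | 2.5 h |

- where a step has two of a species, its rate is k times that concentration squared, and two are used at each turn
- at the start none of reagent is dissolved
- the constants hold at 35 °C; other temperatures follow from the activation energies and enthalpies

- the flask with the highest amount of target, in percent of the substrate charged ("all alike" if they lie within 1.5 percentage points) (green / teal / blue / all alike)
- final target, as a percentage of the substrate charged, in green
- final target, as a percentage of the substrate charged, in teal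
- final target, as a percentage of the substrate charged, in blue

Can I treat those exchanges as balanced? The slowest way in them, isomer back to intermediate, takes about 16.0 min in blue, shorter than the 2.5 h run, and the isomer exchange speeds up 83 times from blue to teal. So I take intermediate, target and isomer as one pool. In blue the constants stand as given, and the target share is 0.400. By target share I mean the fraction of the pool standing as target once both exchanges balance: the first equilibrium constant over one plus both constants.

The objection is that those constants belong to blue's temperature. I work in powers of ten, since enthalpy moves the logarithm of a constant in proportion to the change in inverse temperature. For green the target constant shifts by −0.509 of a power of ten and the isomer constant by −0.369. For teal they shift by −0.947 and −0.686. The target constant loses more, so the share falls to 0.256 in green and 0.144 in teal.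

But a share of what? Substrate feeds the pool and reagent drains it through target, and reagent enters both rates, so it cancels. What remains is a selectivity factor: the drain constant times the share over the feed constant, 1.00 in blue, 0.552 in green and 0.275 in teal. The pool crests at this factor raised to the power factor over one minus factor, or at the inverse of e when the factor is one. Times the share, that caps target: 12.3% in green and 8.85% in teal. On these caps my pick is blue.

Does a flask stand at its crest? Setting gas supply against uptake by full substrate, I put blue's reagent near 0.0665 M, which leaves 38.4% of the substrate, close to the crest's 36.8%. This ignores self-condensation and over-reaction, which take reagent away, and falling substrate, which lets reagent rise. So I commit to 14.7% for blue. The same reckoning leaves 12.2% in green, past its crest at 26.5%. Beyond the crest I hold green and teal to their caps.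

The forecast says blue, with 8.6% in green, 2.1% in teal and 13.8% in blue. It takes the same view, that “intermediate, target and isomer form an equilibrated pool”, and puts blue's share at 0.38, slightly lagged, where I have the balanced value.

The simulation puts blue highest, at 13.8%, with green at 8.42% and teal at 2.11%. Green's readings at 2.50 h give a target share of 0.253 against my 0.256, and the teal neighbour read at 1.5 h gives 0.144 against my 0.144. In teal, substrate was still feeding the pool at 1.25 h, with 13.2% of it left and over-reaction product at 26.0%. Reagent went on converting target while substrate fell to 0.0284%, and over-reaction product reached 85.4% at 2.50 h.

The numbers are those of an exercise; no experiment stands behind them.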